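**Retrosynthetic overview**
1. The target comes from global hydrogenolysis of its hepta-O-benzyl ether, in which only the upper unit carries benzyl groups.
2. The C4–C8 bond is cut into purchased (−)-EGCG (all lower-unit rings intact) and the C4 cation of an all-cis upper-unit 4-ol 3-gallate. The gallate shields the α face, which gives the 4β linkage.
3. That 4-ol 3-gallate comes from a tricyclic 3,4-O-phenylboronate by exchanging the boron clamp for one galloyl group.
4. The boronate comes from 3,5-bis(benzyloxy)phenol, PhB(OH)2 and an enantiopure cis-epoxy aldehyde in one flask, forming the C4–C4a and O1–C2 bonds. The epoxy aldehyde comes from a Z-cinnamate by Mn-salen epoxidation.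
5. Ring order: the oxirane forms first (step 2, sacrificial). Pyran ring C and the dioxaborolane then form together (step 4). The boron ring is removed in step 5. Rings A and B, the galloyl rings and the whole lower unit are purchased.

Assumption: every compound marked as starting material in the compound list and every reagent named in a Conditions line is a catalogue item, and the C4 centre of the non-isolated boron intermediate is left undefined because it converges in the same flask.

**Step 1**
Reactants: 1 3,4-bis(benzyloxy)benzaldehyde; 2 ethyl 2-(diphenoxyphosphoryl)acetate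
Product: 3 ethyl (Z)-3-[3,4-bis(benzyloxy)phenyl]prop-2-enoate
Conditions: NaH, THF, −78 to 0 °C
Reagents that add atoms: none
Why: In this Ando-type Horner–Wadsworth–Emmons olefination the electron-poor diaryl phosphonate makes oxaphosphetane collapse fast and kinetically Z-selective (usually above 9:1 for aryl aldehydes), and no stereocentre is formed.

**Step 2**
Reactants: 3 ethyl (Z)-3-[3,4-bis(benzyloxy)phenyl]prop-2-enoate
Product: 4 ethyl (2S,3S)-3-[3,4-bis(benzyloxy)phenyl]oxirane-2-carboxylate (cis)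
Conditions: aq. NaOCl (pH 11.3, Na2HPO4), (S,S)-[N,N'-bis(3,5-di-tert-butylsalicylidene)-1,2-cyclohexanediaminato]MnCl (5 mol%), 4-phenylpyridine N-oxide (20 mol%), CH2Cl2, 4 °C
Reagents that add atoms: sodium hypochlorite, [Na+].[O-]Cl
Why: cis-Cinnamates, including para-alkoxy ones, are privileged substrates for the Jacobsen–Katsuki epoxidation, and side-on approach over the (S,S)-diamine backbone delivers oxygen to one face and sets both centres as the (2S,3S)-cis-epoxide, with the minor trans-epoxide removed by chromatography.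

**Step 3**
Reactants: 4 ethyl (2S,3S)-3-[3,4-bis(benzyloxy)phenyl]oxirane-2-carboxylate
Product: 5 (2S,3S)-3-[3,4-bis(benzyloxy)phenyl]oxirane-2-carbaldehyde (cis)
Conditions: (i-Bu)2AlH (1.05 equiv), toluene, −78 °C; aq. potassium sodium tartrate work-up
Reagents that add atoms: none
Why: In this partial ester reduction the tetrahedral aluminium hemiacetal is stable at −78 °C and collapses only on work-up, so the aldehyde is not over-reduced and neither oxirane centre is touched.

**Step 4 (key step)**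
Reactants: 5 (2S,3S)-3-[3,4-bis(benzyloxy)phenyl]oxirane-2-carbaldehyde; 6 3,5-bis(benzyloxy)phenol
Product: 8 (2R,3R,4R)-5,7,3',4'-tetra-O-benzylflavan-3,4-diol 3,4-O-phenylboronate (all-cis), via epoxy benzodioxaborin 7 (not isolated)
Conditions: PhB(OH)2 (1.1 equiv), EtCO2H (20 mol%), 4 Å MS, toluene, 40 °C, slow addition of 5
Reagents that add atoms: phenylboronic acid, OB(O)c1ccccc1
Why: Proposed new method: phenylboronic acid first ties phenol 6 and aldehyde 5 into a mixed boronate so that the ortho carbon attacks the carbonyl through a six-membered transition state (C4–C4a bond, giving 7), acid-catalysed B–O(aryl) exchange then frees the phenol while boron, still held on O4, chelates the oxirane oxygen, and the phenol opens the activated benzylic C2–O bond from the rear in a 6-endo mode, so that C2 is inverted to R, C3 keeps its C–O bond (R), and boron ends as a clamp on the cis-3,4-diol into which both C4 epimers drain because the benzylic C4–O bond ionises reversibly; pyran ring C and the dioxaborolane therefore form in one operation, and the closest known reaction types are the Nagata–Lau boronic-acid-templated ortho-hydroxyalkylation of phenols and the Lewis-acid-promoted 6-endo opening of aryl oxiranes by ortho-phenols used for flavan-3-ols.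

**Step 5**
Reactants: 8 (2R,3R,4R)-5,7,3',4'-tetra-O-benzylflavan-3,4-diol 3,4-O-phenylboronate; 9 3,4,5-tris(benzyloxy)benzoic acid
Product: 11 (2R,3R,4R)-5,7,3',4'-tetra-O-benzyl-4-hydroxyflavan-3-yl 3,4,5-tris(benzyloxy)benzoate, via free cis-3,4-diol 10 (not isolated)
Conditions: pinacol (1.05 equiv), CH2Cl2, rt, 1 h; then 9 (1.1 equiv), DCC (1.2 equiv), DMAP (20 mol%), 0 °C to rt
Reagents that add atoms: none
Why: Boronate transesterification (the pinacol ester is far more stable than that of a cyclohexane-type cis-diol) is followed by Steglich esterification with one equivalent of acid, base-mediated acyl migration settles the ester on O3, any 4-O-acyl or diacyl by-product is harmless because it ionises to the same acyloxonium-capped C4 cation in step 6, and no stereocentre is touched.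

**Step 6**
Reactants: 11 (2R,3R,4R)-5,7,3',4'-tetra-O-benzyl-4-hydroxyflavan-3-yl 3,4,5-tris(benzyloxy)benzoate; 12 (−)-epigallocatechin 3-O-gallate (EGCG, 4 equiv, excess recovered)
Product: 13 5,7,3',4'-tetra-O-benzyl-3-O-(tri-O-benzylgalloyl)epicatechin-(4β→8)-(−)-epigallocatechin 3-O-gallate
Conditions: BF3·OEt2 (30 mol%), THF–CH2Cl2 (1:1), −20 to 0 °C
Reagents that add atoms: none
Why: In this acid-catalysed SN1 Friedel–Crafts (biomimetic interflavan) coupling ring A expels the benzylic 4-OH, the 3-O-galloyl carbonyl caps the α face of the cation, and the free-phenolic and therefore more nucleophilic ring A of EGCG attacks through C8 from the β face, giving the 3,4-trans (4R) linkage, while excess 12 suppresses oligomers and the benzylated product separates easily from it.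

**Step 7**
Reactants: 13 5,7,3',4'-tetra-O-benzyl-3-O-(tri-O-benzylgalloyl)epicatechin-(4β→8)-(−)-epigallocatechin 3-O-gallate
Product: 14 (−)-epicatechin 3-O-gallate-(4β→8)-(−)-epigallocatechin 3-O-gallate (CNP0296769.1)
Conditions: H2 (1 atm), Pd(OH)2/C, THF–MeOH–H2O, rt
Reagents that add atoms: none
Why: Heterogeneous hydrogenolysis cleaves the seven O-benzyl ethers while the gallate esters, both C2–O1 bonds and the C4–C8 bond persist at 1 atm, so all five stereocentres are retained.

**Compound list**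
1 | 3,4-bis(benzyloxy)benzaldehyde | O=Cc1ccc(OCc2ccccc2)c(OCc2ccccc2)c1 | starting material
2 | ethyl 2-(diphenoxyphosphoryl)acetate | CCOC(=O)CP(=O)(Oc1ccccc1)Oc1ccccc1 | starting material
3 | ethyl (Z)-3-[3,4-bis(benzyloxy)phenyl]prop-2-enoate | CCOC(=O)/C=C\c1ccc(OCc2ccccc2)c(OCc2ccccc2)c1 | intermediate
4 | ethyl (2S,3S)-3-[3,4-bis(benzyloxy)phenyl]oxirane-2-carboxylate (cis) | CCOC(=O)[C@H]1O[C@H]1c1ccc(OCc2ccccc2)c(OCc2ccccc2)c1 | intermediate
5 | (2S,3S)-3-[3,4-bis(benzyloxy)phenyl]oxirane-2-carbaldehyde (cis) | O=C[C@H]1O[C@H]1c1ccc(OCc2ccccc2)c(OCc2ccccc2)c1 | intermediate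
6 | 3,5-bis(benzyloxy)phenol | Oc1cc(OCc2ccccc2)cc(OCc2ccccc2)c1 | starting material
7 | 5,7-bis(benzyloxy)-2-phenyl-4-(cis-3-aryloxiran-2-yl)-4H-1,3,2-benzodioxaborin, oxirane configuration of 5 retained, both C4 epimers | C(c1ccccc1)Oc1cc(OCc2ccccc2)c2c(c1)OB(c1ccccc1)OC2[C@H]1O[C@H]1c1ccc(OCc3ccccc3)c(OCc3ccccc3)c1 | intermediate (not isolated)
8 | (2R,3R,4R)-5,7,3',4'-tetra-O-benzylflavan-3,4-diol 3,4-O-phenylboronate (2,3-cis-3,4-cis) | C(c1ccccc1)Oc1cc(OCc2ccccc2)c2c(c1)O[C@H](c1ccc(OCc3ccccc3)c(OCc3ccccc3)c1)[C@@H]1OB(c3ccccc3)O[C@@H]12 | intermediate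
9 | 3,4,5-tris(benzyloxy)benzoic acid | O=C(O)c1cc(OCc2ccccc2)c(OCc2ccccc2)c(OCc2ccccc2)c1 | starting material
10 | (2R,3R,4R)-5,7,3',4'-tetra-O-benzylflavan-3,4-diol | C(c1ccccc1)Oc1cc(OCc2ccccc2)c2c(c1)O[C@H](c1ccc(OCc3ccccc3)c(OCc3ccccc3)c1)[C@H](O)[C@@H]2O | intermediate (not isolated)
11 | (2R,3R,4R)-5,7,3',4'-tetra-O-benzyl-4-hydroxyflavan-3-yl 3,4,5-tris(benzyloxy)benzoate | C(c1ccccc1)Oc1cc(OCc2ccccc2)c2c(c1)O[C@H](c1ccc(OCc3ccccc3)c(OCc3ccccc3)c1)[C@H](OC(=O)c1cc(OCc3ccccc3)c(OCc3ccccc3)c(OCc3ccccc3)c1)[C@@H]2O | intermediate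
12 | (−)-epigallocatechin 3-O-gallate (2R,3R) | O=C(O[C@@H]1Cc2c(O)cc(O)cc2O[C@@H]1c1cc(O)c(O)c(O)c1)c1cc(O)c(O)c(O)c1 | starting material
13 | 5,7,3',4'-tetra-O-benzyl-3-O-(tri-O-benzylgalloyl)epicatechin-(4β→8)-(−)-epigallocatechin 3-O-gallate | O=C(O[C@@H]1[C@@H](c2c(O)cc(O)c3c2O[C@H](c2cc(O)c(O)c(O)c2)[C@H](OC(=O)c2cc(O)c(O)c(O)c2)C3)c2c(OCc3ccccc3)cc(OCc3ccccc3)cc2O[C@@H]1c1ccc(OCc2ccccc2)c(OCc2ccccc2)c1)c1cc(OCc2ccccc2)c(OCc2ccccc2)c(OCc2ccccc2)c1 | intermediate
14 | (−)-epicatechin 3-O-gallate-(4β→8)-(−)-epigallocatechin 3-O-gallate | O=C(O[C@@H]1[C@@H](c2c(O)cc(O)c3c2O[C@H](c2cc(O)c(O)c(O)c2)[C@H](OC(=O)c2cc(O)c(O)c(O)c2)C3)c2c(O)cc(O)cc2O[C@@H]1c1ccc(O)c(O)c1)c1cc(O)c(O)c(O)c1 | target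

**Total step count:** 7. **Longest linear sequence:** 7 (1 → 3 → 4 → 5 → 8 → 11 → 13 → 14).

**Steps most likely to fail**

**Step 4.**
- Risk: the electron-rich cis-epoxy aldehyde may rearrange or be C-arylated at C2 before the templated addition occurs. The 6-endo opening may also leak towards an SN1 pathway and give the 2,3-trans product.
- Fallback: this sets out from 5 and 6. Compound 6 is converted into its bromomagnesium phenolate (EtMgBr, Et2O, then CH2Cl2) and 5 is added at −20 °C. This chelate-controlled, ortho-specific hydroxyalkylation needs no acid and allows isolation of the epoxy benzylic alcohol F1. Treating F1 with PhB(OH)2 and 4 Å MS in toluene at rt still closes ring C and the dioxaborolane together, and the route is rejoined at 8.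

**Step 6.**
- Risk: unprotected EGCG may give C6 as well as C8 alkylation, and O-alkylation or self-condensation of 11 may compete.
- Fallback: this sets out from 11 and 12. Compound 12 is perbenzylated (BnBr, K2CO3, DMF) to octa-O-benzyl-EGCG F2, in which C8 is the only readily accessible nucleophilic carbon. F2 is coupled with 11 (TMSOTf, CH2Cl2, −78 °C) to the pentadeca-O-benzyl dimer F3. This is hydrogenolysed over Pd(OH)2/C as in step 7, and the route is rejoined at 14.

**Step 2.**
- Risk: radical leakage with the very electron-rich styrene may raise the proportion of trans-epoxide or erode the ee.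
- Fallback: this sets out from 3, which is reduced with (i-Bu)2AlH (2.2 equiv, −78 °C) to the (Z)-allylic alcohol F4. Hydroxyl-directed Sharpless epoxidation (Ti(OiPr)4, D-(−)-diethyl tartrate, t-BuOOH, 4 Å MS, CH2Cl2, −20 °C) gives the cis-epoxy alcohol F5. Parikh–Doering oxidation (SO3·pyridine, DMSO, Et3N) rejoins the route at 5 and bypasses 4.

**Further compounds**
F1 | step 4 | 3,5-bis(benzyloxy)-2-{hydroxy[cis-3-(3,4-bis(benzyloxy)phenyl)oxiran-2-yl]methyl}phenol, oxirane configuration of 5 retained, carbinol epimers | Oc1cc(OCc2ccccc2)cc(OCc2ccccc2)c1C(O)[C@H]1O[C@H]1c1ccc(OCc2ccccc2)c(OCc2ccccc2)c1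
F2 | step 6 | octa-O-benzyl-(−)-epigallocatechin 3-O-gallate | O=C(O[C@@H]1Cc2c(OCc3ccccc3)cc(OCc3ccccc3)cc2O[C@@H]1c1cc(OCc2ccccc2)c(OCc2ccccc2)c(OCc2ccccc2)c1)c1cc(OCc2ccccc2)c(OCc2ccccc2)c(OCc2ccccc2)c1
F3 | step 6 | pentadeca-O-benzyl epicatechin 3-O-gallate-(4β→8)-epigallocatechin 3-O-gallate | O=C(O[C@@H]1[C@@H](c2c(OCc3ccccc3)cc(OCc3ccccc3)c3c2O[C@H](c2cc(OCc4ccccc4)c(OCc4ccccc4)c(OCc4ccccc4)c2)[C@H](OC(=O)c2cc(OCc4ccccc4)c(OCc4ccccc4)c(OCc4ccccc4)c2)C3)c2c(OCc3ccccc3)cc(OCc3ccccc3)cc2O[C@@H]1c1ccc(OCc2ccccc2)c(OCc2ccccc2)c1)c1cc(OCc2ccccc2)c(OCc2ccccc2)c(OCc2ccccc2)c1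
F4 | step 2 | (Z)-3-[3,4-bis(benzyloxy)phenyl]prop-2-en-1-ol | OC/C=C\c1ccc(OCc2ccccc2)c(OCc2ccccc2)c1
F5 | step 2 | [(2R,3S)-3-[3,4-bis(benzyloxy)phenyl]oxiran-2-yl]methanol (cis) | OC[C@H]1O[C@H]1c1ccc(OCc2ccccc2)c(OCc2ccccc2)c1
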